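Hold the clock at 2.50 h and the two earlier runs seem to be the wrong way round.

| flask | substrate | gas phase | remark | time |
|---|---|---|---|---|
| autumn | 0.037 M (fed, over 50 min) | 7.8 mM (held) | run made earlier; the fed solution adds 0.20 times the starting volume |  |
| spring | 0.12 M (fed, over 50 min) | 7.8 mM (held) | run made earlier; the fed solution adds 0.20 times the starting volume |  |
| elm | 0.15 M | 7.8 mM | everything together at the start, the whole solution of substrate included, so that from the start the volume is larger by 0.20 times the starting volume | 4.0 h |
| ash | 0.050 M (fed, over 50 min) | 7.8 mM (held) | the fed solution adds 0.20 times the starting volume | 2.5 h |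

- autumn (time / h: product / %): 0.417: 1.4; 0.833: 7.7; 1.33: 15.9; 1.50: 18.1; 2.00: 23.6; 2.50: 29.2
- spring (time / h: product / %): 0.200: 1.2; 0.333: 0.3; 0.500: 3.0; 0.833: 5.9; 1.50: 12.2; 2.50: 19.6

(each reading ± 0.5 percentage points)

- which one finishes higher in amount of product, in percent of the substrate charged ("neither" within 2 percentage points) (elm / ash / neither)
- amount of product at the end, in percent of the substrate charged, elm
- amount of product at the end, in percent of the substrate charged, ash

- every charge counts on the volume at the start, and the solution that is fed holds the whole dose
- the numbers in the tables scatter with a standard deviation of 0.5 percentage points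
- at the start none of the gas phase is in solution
- percentages count the whole charge, also what has not yet gone in

1. The puzzle: spring got 3.24 times autumn's charge, yet its product fraction at 2.50 h, 19.6 %, is less than autumn's 29.2 %.

2. Divide spring's fraction by autumn's at equal times. The readings give 0.766 at 0.833 h, 0.674 at 1.50 h and 0.671 at 2.50 h, so the ratio moves early and then reads steady between the last two times; you take it at 2.50 h, as a reading with its scatter.

3. The logarithm of the ratio at 2.50 h over the logarithm of the charge ratio reads −0.339. Call it the charge slope, the apparent order less one. The puzzle clears: spring made 2.18 times autumn's product, which is less than the charge ratio.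

4. Ash has the feed and time of both runs, so you scale autumn's fraction by the charge ratio raised to the slope: 26.4 %.

5. For elm, the slope takes spring's fraction to 18.2 % at 2.50 h, treating elm as if it were fed. Spring's pace fell by the factor 0.783 between its last two intervals. Cut its last pace by that factor once more, scale it the same way, and run it to 4.0 h: 26.2 %.

6. Your two answers differ by less than 2 percentage points, so you say neither.

The forecast says neither, with 26 % for elm and 26.5 % for ash, reading the runs as “it is saturating: K about 0.06 M, initial Vmax about 0.025 M/h”.

The flasks give neither: elm 26.8 %, ash 27.2 %.

    gas phase ⇌ dissolved gas, rate k1*(csat - [dissolved gas]) (kL = 5.63 × 10⁻⁴ s⁻¹)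
    substrate + dissolved gas ⇌ product (K = 110 M⁻¹, k = 0.0146 M⁻¹ s⁻¹)

The neighbouring flask is ash charged with 0.12 M of substrate, time and all else held. Start from ash's 27.2 % and scale by the charge ratio raised to the charge slope −0.339: that gives 20.2 %. At 2.50 h, that neighbouring flask holds 19.6 % product, with 80.4 % of its charged substrate still there.

The data are simulated for substances that don't exist, noise included.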